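(The readings are calculated on assumed constants, and the scatter is random.)

At early times G rises so evenly in this flask that I replace its curve by its mean slope: 10.8% of the E charged in 90.0 s.

in all of them: E 0.050 M; Z 80 µM

|  | D | remark |
|---|---|---|
| epsilon | 0.10 M | the very flask that is asked about, followed so far |
| flask | 0.100 M |  |

epsilon run (percent of the E charged)

| time / s | G / % | E / % |
|---|---|---|
| 10.0 | 1.1 | 98.4 |
| 15.0 | 1.6 | 98.4 |
| 25.0 | 2.9 | 97.0 |
| 40.0 | 5.2 | 94.8 |
| 50.0 | 5.8 | 94.5 |
| 80.0 | 9.9 | 89.4 |
| 90.0 | 10.8 | 89.0 |

(standard deviation of a reading: 0.5 percentage points)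

1. apparent order in D when 50% of the E are converted (percent change of the rate of making G for one percent more D charged)
2. factor on the rate of making G when 50% of the E are converted if Z is charged twice over

- no earlier run changes the charge of Z; that part of a forecast is a guess
- no earlier run changes the charge of D; that part of a forecast is a guess

At that slope 50% of the E goes in 6.94 min, the straight-line half-time. But the same last reading, taken as first order in E, gives 9.10 min, which is 1.31 times as long, and the readings seem to allow both.

The contradiction clears when I reckon the error of the mean. A first-order curve through the same end point leaves the straight line at mid-run by 0.154% of the charge, less than the scatter of 0.5 percentage points. So I can't tell the two apart here, and I commit to a half-time between those two values. No earlier run varies D or Z, so my reckoning stops there.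

The forecast gives 0.4 for the order in D (range 0 to 1.3), on “a modest local order”, and 2 for the factor on doubling Z (range 1.4 to 2.6).

The flask gives an order in D of −0.067 and a factor of 1.85.

    E + Z ⇌ J (K = 21.3 L mol⁻¹, k = 7380 L mol⁻¹ min⁻¹)
    J → Z + G (k = 137 min⁻¹)
    2 J ⇌ Q (K = 26000 L mol⁻¹, k = 4000 L mol⁻¹ min⁻¹)
    D + Z ⇌ X (K = 20.0 L mol⁻¹, k = 3840 L mol⁻¹ min⁻¹)
    X → Z + L (k = 664 min⁻¹)

The flask passes 50% at 8.88 min, which is 1.28 times the straight-line half-time. The exchange between two J and Q, by that step alone and both ways together, relaxes with a half-life of 1.49 min at 5.00 min, shorter than that passing time. At 50% conversion, with each Q counted as two, the catalyst stands as J at 20.1% and as Q at 18.6%.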